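A ratio of target percentages taken at one time between two charges shows how far the charge matters. If every step were first-order, each percentage curve would be blind to the charge and the ratio would be 1, so that value is the zero of the scale.

| flask | substrate | remark | time |
|---|---|---|---|
| south-east | 0.27 M | run made earlier |  |
| west | 0.40 M | run made earlier |  |
| Sunday's | 0.53 M |  | 1.0 min |
| Wednesday's | 0.53 M |  | 2.0 min |

| south-east: time / min | south-east: target / % | west: time / min | west: target / % |
|---|---|---|---|
| 0.200 | 3.6 | 0.667 | 23.7 |
| 0.417 | 12.3 | 1.33 | 50.1 |
| 1.00 | 39.1 | 2.00 | 67.2 |
| 2.50 | 74.4 | 2.50 | 74.3 |

(standard deviation of a reading: 0.5 percentage points)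

- in percentages every species weighs as the substrate in it: one side product B counts as two
- for target the crystals are counted in
- as a solid, counted per litre of solution: crystals
- steps under discussion: substrate -> side product A; intermediate -> target; intermediate -> decomposed reagent; crystals <-> target; substrate -> intermediate; substrate + intermediate -> side product B

* which of the two ends with the higher amount of target, in percent of the substrate charged ("neither" if they lie within 2 percentage points) (Sunday's / Wednesday's / neither)
* target at the end, in percent of the substrate charged, Sunday's
* target at the end, in percent of the substrate charged, Wednesday's

Both earlier runs were read at 2.50 min, one charge step of 0.130 M apart: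

f = 74.3% / 74.4% = 0.999

Here f is the charge factor, target in the richer run over target in the leaner run at equal time. Wednesday's lies one step above the west run, with 0.130 M more substrate, and Sunday's two steps above the south-east run. Each has a reading at its own time, so W and S, the estimates for Wednesday's and Sunday's, are:

W = 67.2% × f = 67.1%

S = 39.1% × f × f = 39.0%

The objection is that f rests on one pair of readings, with a scatter of

0.00950

A small charge effect could hide in that. Carried through, it moves W by 0.64 percentage points and S by 0.74 points, while W stands 28 points above S, far more than the margin. So the order holds and the values stay soft. Crystals might appear at the higher charge, but they are counted in target, so that objection falls.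

The forecast names Wednesday's, with 37.7% (35.5% to 39.5%) for Sunday's and 66% (63.5% to 68%) for Wednesday's. Both lie lower than this reckoning, on its ground: “That hints at a weak bimolecular loss to side product B”.

    substrate → side product A (k = 0.00120 s⁻¹)
    intermediate → target (k = 0.0480 s⁻¹)
    intermediate → decomposed reagent (k = 0.00100 s⁻¹)
    crystals ⇌ target, rate k4*(cs4 - [target]) while solid is left; crystals form when [target] > cs4 (solubility = 0.340 M, k = 0.110 s⁻¹)
    substrate → intermediate (k = 0.0140 s⁻¹)
    substrate + intermediate → side product B (k = 0.00750 M⁻¹ s⁻¹)

Wednesday's ends higher, with 65.7% against 38.2% for Sunday's. Wednesday's over the west reading gives a factor of 0.978 for its step, below the f of 0.999. The south-east recipe raised to 0.53 M and read at 2.50 min stands at 72.8%, where the 74.7% of the south-east recipe itself, multiplied by f for each of the two steps, gives 74.6%. In Wednesday's at 0.585 min, intermediate goes to target 21 times faster than to side product B, a selectivity factor. Side product B, made by the bimolecular step from substrate and intermediate, holds 5.07% of the substrate charged in Wednesday's at 2.00 min.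

All runs are calculated with constants of no real substance; noise was put on by code.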